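**Retrosynthetic overview**
1. Carotenoid numbering is used: C1 = CMe2, C2–C4 = ring CH2, C5 = C(OH)CH3, C6 = chain-bearing carbinol, C7–C12′ = chain. The acid comes from the C25 aldehyde (Pinnick), and C11=C12 from a Wittig union of a C15 phosphonium salt with the commercial C10 dialdehyde.
2. C6–C7 comes from chelate-controlled addition of the commercial C5 enynol to (R)-2-hydroxy-2,6,6-trimethylcyclohexanone (C5 relays its configuration to C6, giving the trans-diol); C7=C8 (E) comes from trans-hydroalumination.
3. The one ring is closed in a single operation by an enantioselective [3+3] α,α′-annulation that makes C1–C2 and C4–C5: acyclic 2-(benzyloxy)-4-methylpentan-3-one plus 1-chloro-3-iodopropane.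
4. Enabling feature: ring carbon C6, held at the ketone level, lies between the two fully substituted ring carbons C1 and C5. In the acyclic ketone each of these α-carbons bears exactly one hydrogen, so C1–C6–C5 is a 1,3-dinucleophile that the C2–C3–C4 trimethylene dielectrophile spans without regiochemical ambiguity or over-alkylation.
5. Order of ring formation: only the cyclohexane ring, formed in step 3; everything after it is chain extension on the finished ring.

Key step: step 3

Remark: the target is read as the all-E (5R,6R) acid, i.e. the trans-5,6-diol with the chain cis to the C5 hydroxyl; racemic 1 is used because its stereocentre becomes a planar enolate carbon in step 3.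

**Step 1**
Reactants: 1 2-(benzyloxy)propanoic acid (racemic)
Product: 3 2-(benzyloxy)-N-methoxy-N-methylpropanamide, via acyl imidazole 2 (not isolated)
Conditions: CDI (1.1 equiv), CH2Cl2, 0 °C → rt; then MeNH(OMe)·HCl (1.2 equiv), rt
Reagents that add atoms: N,O-dimethylhydroxylamine hydrochloride, CNOC.Cl
Why: Activation of the acid as the acyl imidazole and acyl substitution by the hydroxylamine (Weinreb amide formation) should be routine for an α-alkoxy acid.

**Step 2**
Reactants: 3 2-(benzyloxy)-N-methoxy-N-methylpropanamide; 4 isopropylmagnesium chloride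
Product: 5 2-(benzyloxy)-4-methylpentan-3-one
Conditions: 4 (1.5 equiv), THF, 0 °C → rt; aq NH4Cl
Reagents that add atoms: none
Why: Weinreb ketone synthesis: the magnesium-chelated tetrahedral adduct should survive until work-up, so a single isopropyl group (C1 with both methyl groups) is delivered.

**Step 3**
Reactants: 5 2-(benzyloxy)-4-methylpentan-3-one; 6 1-chloro-3-iodopropane
Product: 9 (R)-2-(benzyloxy)-2,6,6-trimethylcyclohexan-1-one, via lithium enolate 7 (not isolated), via chloro ketone 8 (not isolated)
Conditions: C2-symmetric N,N′-bis[1-phenyl-2-(piperidin-1-yl)ethyl]propane-1,3-diamine (1.05 equiv, using the enantiomer that gives (R)-9), n-BuLi (2.1 equiv), THF, 0 °C; 5, −78 °C; 6 (1.05 equiv), −78 → 0 °C; aq NH4Cl (amine recovered by acid extraction)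
Reagents that add atoms: none
Why: Proposed new method: the chiral dilithium diamide should remove the single α-hydrogen on the isopropyl side (C1, the kinetic site away from the alkoxy group), the tetrasubstituted enolate 7 displaces iodide from 6 (C1–C2), and the second N–Li of the same amide, still held in the mixed aggregate, then removes the only α-hydrogen left in 8 (C5–H) to give a benzyloxy-chelated (Z)-enolate that displaces chloride (C4–C5). The closest known reaction types are the stepwise α,α′-dialkylation of ketones with 1,3-dihalopropanes and the enantioselective alkylation of lithium enolates and enediolates in mixed aggregates with C2-symmetric chiral lithium amides, which is known for intermolecular construction of tetrasubstituted α-alkoxy carbonyl centres but not for a ring-closing ketone alkylation. The cyclohexanone closes in the 6-(enolendo)-exo-tet mode, in which the enolate carbon can reach the backside of the C–Cl bond, so C-alkylation should be preferred over closure through oxygen. C5, the only stereocentre formed, is set under reagent control: the amide bound in the aggregate shields one face of the planar chelated enolate, and because the three-carbon tether can reach either face, the amine enantiomer that favours the (R)-ketone is assigned by a test reaction. The step needs mono-alkylation of the dihalide before ring closure, C- over O-alkylation and one defined enolization site at each stage. The iodide/chloride reactivity gap should secure the first, lithium in THF the second, and the substrate the third, because each α-carbon of 5 carries exactly one hydrogen, so the carbon alkylated first becomes quaternary and cannot enolize again.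

**Step 4**
Reactants: 9 (R)-2-(benzyloxy)-2,6,6-trimethylcyclohexan-1-one
Product: 10 (R)-2-hydroxy-2,6,6-trimethylcyclohexan-1-one
Conditions: H2 (1 atm), Pd/C (10 wt%), EtOAc, rt
Reagents that add atoms: none
Why: Hydrogenolysis of the benzyl ether should leave the ketone between two quaternary carbons untouched and frees the hydroxyl that serves as the chelating alkoxide in step 5.

**Step 5**
Reactants: 10 (R)-2-hydroxy-2,6,6-trimethylcyclohexan-1-one; 11 (E)-3-methylpent-2-en-4-yn-1-ol
Product: 13 (1S,2R)-1-[(3E)-5-hydroxy-3-methylpent-3-en-1-yn-1-yl]-2,6,6-trimethylcyclohexane-1,2-diol, via magnesium acetylide 12 (not isolated)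
Conditions: 11 (3.0 equiv), EtMgBr (6.0 equiv), THF, 0 → 40 °C; then 10 in THF, 0 °C → rt; aq NH4Cl
Reagents that add atoms: none
Why: Chelation-controlled 1,2-addition of an alkynyl Grignard reagent: the bromomagnesium alkoxide at C5 should hold O5 syn-coplanar (equatorial) to the carbonyl and the C5 methyl axial, so the slim acetylide enters anti to the two axial methyl groups (axial attack), which places C7 cis to O5 and sets C6 of the trans-diol by substrate control from C5.

**Step 6**
Reactants: 13 (1S,2R)-1-[(3E)-5-hydroxy-3-methylpent-3-en-1-yn-1-yl]-2,6,6-trimethylcyclohexane-1,2-diol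
Product: 14 (1R,2R)-1-[(1E,3E)-5-hydroxy-3-methylpenta-1,3-dien-1-yl]-2,6,6-trimethylcyclohexane-1,2-diol
Conditions: NaAlH2(OCH2CH2OCH3)2 (4 equiv), THF, 0 °C → rt; aq potassium sodium tartrate
Reagents that add atoms: none
Why: Hydroxyl-directed trans-hydroalumination of the propargylic alkoxide followed by protonolysis should give the 7E alkene only, with the C9=C10 bond and both carbinol centres untouched.

**Step 7**
Reactants: 14 (1R,2R)-1-[(1E,3E)-5-hydroxy-3-methylpenta-1,3-dien-1-yl]-2,6,6-trimethylcyclohexane-1,2-diol
Product: 16 {(2E,4E)-5-[(1R,2R)-1,2-dihydroxy-2,6,6-trimethylcyclohexyl]-3-methylpenta-2,4-dien-1-yl}triphenylphosphonium bromide, via allylic bromide 15 (not isolated)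
Conditions: PPh3 (1.15 equiv), CBr4 (1.1 equiv), 2,6-lutidine (0.3 equiv), CH2Cl2, −20 °C; then PPh3 (1.2 equiv), rt
Reagents that add atoms: carbon tetrabromide, BrC(Br)(Br)Br; triphenylphosphine, c1ccc(cc1)P(c1ccccc1)c1ccccc1
Why: Appel bromination should be limited to the single primary (allylic) hydroxyl, and the bromide is quaternized in the same flask by SN2 attack of PPh3 at C11; the neutral, buffered medium should keep the acid-labile tertiary dienylic hydroxyl at C6 intact.

**Step 8**
Reactants: 16 {(2E,4E)-5-[(1R,2R)-1,2-dihydroxy-2,6,6-trimethylcyclohexyl]-3-methylpenta-2,4-dien-1-yl}triphenylphosphonium bromide; 17 (2E,4E,6E)-2,7-dimethylocta-2,4,6-trienedial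
Product: 19 (2E,4E,6E,8E,10E,12E)-13-[(1R,2R)-1,2-dihydroxy-2,6,6-trimethylcyclohexyl]-2,7,11-trimethyltrideca-2,4,6,8,10,12-hexaenal, via phosphorus ylide 18 (not isolated)
Conditions: NaOCH3 (1.1 equiv), CH3OH/CH2Cl2, 0 °C; 17 (3 equiv), 0 °C → rt; then reflux in EtOAc (argon, dark)
Reagents that add atoms: none
Why: Wittig olefination of the semi-stabilized allylic ylide with an excess of the symmetrical dialdehyde should form C11=C12 by mono-olefination (the extended polyenal product is the poorer electrophile), and thermal equilibration should convert the hindered 11Z isomer into the all-E chain.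

**Step 9**
Reactants: 19 (2E,4E,6E,8E,10E,12E)-13-[(1R,2R)-1,2-dihydroxy-2,6,6-trimethylcyclohexyl]-2,7,11-trimethyltrideca-2,4,6,8,10,12-hexaenal
Product: 20 (2E,4E,6E,8E,10E,12E)-13-[(1R,2R)-1,2-dihydroxy-2,6,6-trimethylcyclohexyl]-2,7,11-trimethyltrideca-2,4,6,8,10,12-hexaenoic acid
Conditions: NaClO2 (3 equiv), NaH2PO4 (3 equiv), 2-methylbut-2-ene (30 equiv), t-BuOH/THF/H2O, 0 °C → rt, dark
Reagents that add atoms: sodium chlorite, [Na+].[O-]Cl=O
Why: Pinnick oxidation should convert the conjugated aldehyde into the acid without touching the tertiary alcohols, the large excess of 2-methylbut-2-ene intercepting HOCl before it can attack the polyene.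

**Compound list**
1 | 2-(benzyloxy)propanoic acid (racemic) | CC(OCc1ccccc1)C(=O)O | starting material
2 | 2-(benzyloxy)-1-(1H-imidazol-1-yl)propan-1-one (racemic) | CC(OCc1ccccc1)C(=O)n1ccnc1 | intermediate
3 | 2-(benzyloxy)-N-methoxy-N-methylpropanamide (racemic) | CC(OCc1ccccc1)C(=O)N(C)OC | intermediate
4 | isopropylmagnesium chloride | CC(C)[Mg]Cl | starting material
5 | 2-(benzyloxy)-4-methylpentan-3-one (racemic) | CC(C)C(=O)C(C)OCc1ccccc1 | intermediate
6 | 1-chloro-3-iodopropane | ClCCCI | starting material
7 | lithium 4-(benzyloxy)-2-methylpent-2-en-3-olate | CC(C)=C(O[Li])C(C)OCc1ccccc1 | intermediate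
8 | 2-(benzyloxy)-7-chloro-4,4-dimethylheptan-3-one (racemic) | CC(OCc1ccccc1)C(=O)C(C)(C)CCCCl | intermediate
9 | (R)-2-(benzyloxy)-2,6,6-trimethylcyclohexan-1-one | O=C1C(C)(C)CCC[C@@]1(C)OCc1ccccc1 | intermediate
10 | (R)-2-hydroxy-2,6,6-trimethylcyclohexan-1-one | O=C1C(C)(C)CCC[C@@]1(C)O | intermediate
11 | (E)-3-methylpent-2-en-4-yn-1-ol | C#C/C(C)=C/CO | starting material
12 | bromo[(E)-5-(bromomagnesiooxy)-3-methylpent-3-en-1-yn-1-yl]magnesium | Br[Mg]OC/C=C(C)/C#C[Mg]Br | intermediate
13 | (1S,2R)-1-[(3E)-5-hydroxy-3-methylpent-3-en-1-yn-1-yl]-2,6,6-trimethylcyclohexane-1,2-diol | OC/C=C(C)/C#C[C@@]1(O)C(C)(C)CCC[C@@]1(C)O | intermediate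
14 | (1R,2R)-1-[(1E,3E)-5-hydroxy-3-methylpenta-1,3-dien-1-yl]-2,6,6-trimethylcyclohexane-1,2-diol | OC/C=C(C)/C=C/[C@@]1(O)C(C)(C)CCC[C@@]1(C)O | intermediate
15 | (1R,2R)-1-[(1E,3E)-5-bromo-3-methylpenta-1,3-dien-1-yl]-2,6,6-trimethylcyclohexane-1,2-diol | BrC/C=C(C)/C=C/[C@@]1(O)C(C)(C)CCC[C@@]1(C)O | intermediate
16 | {(2E,4E)-5-[(1R,2R)-1,2-dihydroxy-2,6,6-trimethylcyclohexyl]-3-methylpenta-2,4-dien-1-yl}triphenylphosphonium bromide | C(/C=C(C)/C=C/[C@@]1(O)C(C)(C)CCC[C@@]1(C)O)[P+](c1ccccc1)(c1ccccc1)c1ccccc1.[Br-] | intermediate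
17 | (2E,4E,6E)-2,7-dimethylocta-2,4,6-trienedial | O=C/C(C)=C/C=C/C=C(C)/C=O | starting material
18 | {(2E,4E)-5-[(1R,2R)-1,2-dihydroxy-2,6,6-trimethylcyclohexyl]-3-methylpenta-2,4-dien-1-ylidene}triphenyl-λ5-phosphane | C(/C=C(C)/C=C/[C@@]1(O)C(C)(C)CCC[C@@]1(C)O)=P(c1ccccc1)(c1ccccc1)c1ccccc1 | intermediate
19 | (2E,4E,6E,8E,10E,12E)-13-[(1R,2R)-1,2-dihydroxy-2,6,6-trimethylcyclohexyl]-2,7,11-trimethyltrideca-2,4,6,8,10,12-hexaenal | CC(/C=C/C=C(C)/C=C/[C@@]1(O)C(C)(C)CCC[C@@]1(C)O)=C\C=C\C=C(/C)C=O | intermediate
20 | (2E,4E,6E,8E,10E,12E)-13-[(1R,2R)-1,2-dihydroxy-2,6,6-trimethylcyclohexyl]-2,7,11-trimethyltrideca-2,4,6,8,10,12-hexaenoic acid | CC(/C=C/C=C(C)/C=C/[C@@]1(O)C(C)(C)CCC[C@@]1(C)O)=C\C=C\C=C(/C)C(=O)O | target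

**Step count**
Total steps: 9. Longest linear sequence: 9 steps (1 → 20).

**Steps most likely to fail**

Step 3 (Proposed new method). The ring-closing alkylation may show too little facial discrimination. A first alkylation at C5 instead of C1 would set the stereocentre in a different, intermolecular event. The iodide may alkylate the amide nitrogen, and the hindered alkoxy enolate may close through oxygen. The fallback uses only known chemistry (self-regeneration of stereocentres) and sets out from 6:
- 6 alkylates the lithium enolate (LiN(i-Pr)2, THF, −78 °C) of commercial (2S,5S)-2-tert-butyl-5-methyl-1,3-dioxolan-4-one anti to the tert-butyl group, giving (2S,5R)-2-tert-butyl-5-(3-chloropropyl)-5-methyl-1,3-dioxolan-4-one F1.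
- Isopropyllithium (THF, −78 °C) opens the lactone to (R)-7-chloro-4-hydroxy-2,4-dimethylheptan-3-one F2, with loss of pivalaldehyde on work-up.
- MOMCl/i-Pr2NEt gives (R)-7-chloro-4-(methoxymethoxy)-2,4-dimethylheptan-3-one F3; protection is needed because the free tertiary alkoxide would close a tetrahydrofuran onto the chloride.
- KN(SiMe3)2 with NaI (THF, −78 °C → rt) closes the ring at C1 in the 6-(enolendo)-exo-tet mode to (R)-2-(methoxymethoxy)-2,6,6-trimethylcyclohexan-1-one F4.
- HCl in CH3OH removes the acetal, and the route is rejoined at 10.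

Step 5. Addition to a carbonyl flanked by two quaternary carbons may be slow. Prolonged warming may then allow a base-promoted α-ketol shift of the magnesium alkoxide of 10, and the poorly soluble bis-magnesium reagent may erode chelate control. The fallback sets out from 10: the small, soluble ethynylmagnesium bromide (HC≡CMgBr, THF, 0 °C → rt) is added under the same chelate control to give (1S,2R)-1-ethynyl-2,6,6-trimethylcyclohexane-1,2-diol F5. The C8–C9 bond is then made by Sonogashira coupling with (E)-3-iodobut-2-en-1-ol (Pd(PPh3)2Cl2, CuI, Et3N), which returns to 13.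

Step 7. Adventitious HBr may ionize the tertiary dienylic hydroxyl at C6, leading to cyclization of O5 onto C8 or to dehydration, and the allylic bromide may transpose. The fallback sets out from 14: selective acetylation of the primary hydroxyl (Ac2O, pyridine, 0 °C) gives (2E,4E)-5-[(1R,2R)-1,2-dihydroxy-2,6,6-trimethylcyclohexyl]-3-methylpenta-2,4-dien-1-yl acetate F6. Ionization of the acetate by Pd(PPh3)4 (cat.) with capture of the allyl complex by PPh3 in the presence of NaBr (THF/CH3OH, rt) gives the phosphonium salt under neutral conditions and returns to 16.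

**Further compounds**
F1 | step 3 | (2S,5R)-2-tert-butyl-5-(3-chloropropyl)-5-methyl-1,3-dioxolan-4-one | C[C@]1(CCCCl)O[C@H](C(C)(C)C)OC1=O
F2 | step 3 | (R)-7-chloro-4-hydroxy-2,4-dimethylheptan-3-one | ClCCC[C@@](C)(O)C(=O)C(C)C
F3 | step 3 | (R)-7-chloro-4-(methoxymethoxy)-2,4-dimethylheptan-3-one | ClCCC[C@@](C)(OCOC)C(=O)C(C)C
F4 | step 3 | (R)-2-(methoxymethoxy)-2,6,6-trimethylcyclohexan-1-one | O=C1C(C)(C)CCC[C@@]1(C)OCOC
F5 | step 5 | (1S,2R)-1-ethynyl-2,6,6-trimethylcyclohexane-1,2-diol | C#C[C@@]1(O)C(C)(C)CCC[C@@]1(C)O
F6 | step 7 | (2E,4E)-5-[(1R,2R)-1,2-dihydroxy-2,6,6-trimethylcyclohexyl]-3-methylpenta-2,4-dien-1-yl acetate | CC(=O)OC/C=C(C)/C=C/[C@@]1(O)C(C)(C)CCC[C@@]1(C)O
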